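**Retrosynthetic overview**
- Target 21 comes from phenol 15 by benzylation, removal of the alkyl silyl ether, esterification with stearoyl chloride 19 and a final double hydrogenolysis.
- Structural feature: ring carbons C2 to C6 of the benzene (H, O, O, OMe, H) are C2 to C6 of the 3,5-dioxygenated 4-pyranone 6, and C1 with its three-carbon chain stands where the pyranone oxygen O1 was.
- Key disconnections: C1–C2 (the ylide from salt 9 adds to the 4-silyloxypyrylium ion of 6) and C1=C6 (intramolecular Wittig after the 2H-pyran opens); together they exchange O1 for the ylide carbon.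
- Pyranone 6 comes from benzyl glycidyl ether 1 by methanolysis, oxidation, double aminomethylenation with 4 and acid cyclisation; salt 9 comes from bromide 7 and PPh3 8.
- Ring order: the pyranone ring (step 4), then the benzene ring that replaces it (step 6).

Key step: step 6

Assumption: the target has no stereocentre, so racemic benzyl glycidyl ether is used; (4-bromobutoxy)(tert-butyl)dimethylsilane, benzyl bromide and stearoyl chloride are taken as purchased.

**Step 1**
Reactants: 1 benzyl glycidyl ether (racemic)
Product: 2 1-(benzyloxy)-3-methoxypropan-2-ol (racemic)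
Conditions: NaOMe (0.2 equiv), MeOH, reflux
Reagents that add atoms: methanol, CO
Why: Base-catalysed epoxide alcoholysis, in which methoxide attacks the terminal carbon by SN2; the carbinol centre is racemic and is removed in step 2.

**Step 2**
Reactants: 2 1-(benzyloxy)-3-methoxypropan-2-ol
Product: 3 1-(benzyloxy)-3-methoxypropan-2-one
Conditions: TEMPO (cat.), KBr (cat.), NaOCl, NaHCO3, CH2Cl2/H2O, 0 °C
Reagents that add atoms: none
Why: Anelli oxidation, in which the oxoammonium salt made from TEMPO and NaOCl should oxidise the secondary alcohol to the ketone under buffered two-phase conditions that leave both ethers alone.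

**Step 3**
Reactants: 3 1-(benzyloxy)-3-methoxypropan-2-one; 4 N,N-dimethylformamide dimethyl acetal (5 equiv)
Product: 5 (1Z,4Z)-2-(benzyloxy)-1,5-bis(dimethylamino)-4-methoxypenta-1,4-dien-3-one
Conditions: neat, 110 °C, MeOH distilled off
Reagents that add atoms: none
Why: Aminomethylenation with an amide acetal, in which each alkoxy-activated alpha-methylene condenses to a vinylogous amide and distilling off methanol drives the slower second condensation; the alkene geometry is labile and irrelevant to step 4.

**Step 4**
Reactants: 5 (1Z,4Z)-2-(benzyloxy)-1,5-bis(dimethylamino)-4-methoxypenta-1,4-dien-3-one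
Product: 6 3-(benzyloxy)-5-methoxy-4H-pyran-4-one
Conditions: 2 M HCl, THF, 50 °C
Reagents that add atoms: water, O
Why: Classical 4-pyranone synthesis from a bis(aminomethylene) ketone, in which one enaminone is hydrolysed to the hydroxymethylene ketone and its enol oxygen then adds 6-endo to the other enaminone with loss of dimethylamine.

**Step 5**
Reactants: 7 (4-bromobutoxy)(tert-butyl)dimethylsilane; 8 triphenylphosphine
Product: 9 [4-(tert-butyldimethylsilyloxy)butyl]triphenylphosphonium bromide
Conditions: MeCN, reflux
Reagents that add atoms: none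
Why: SN2 quaternisation of triphenylphosphine by an unhindered primary bromide under neutral anhydrous conditions that a silyl ether tolerates.

**Step 6**
Reactants: 6 3-(benzyloxy)-5-methoxy-4H-pyran-4-one; 9 [4-(tert-butyldimethylsilyloxy)butyl]triphenylphosphonium bromide
Product: 15 2-(benzyloxy)-4-[3-(tert-butyldimethylsilyloxy)propyl]-6-methoxyphenol, via silyloxypyrylium triflate 10 (not isolated), via phosphorus ylide 11 (not isolated), via 2H-pyran phosphonium triflate 12 (not isolated), via ylide dienal 13 (not isolated), via aryl silyl ether 14 (not isolated)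
Conditions: 6, tBuMe2SiOTf (1.0 equiv), CH2Cl2, rt; ylide 11 [from 9, KN(SiMe3)2 (1.0 equiv), THF, −78 to 0 °C] added at −78 °C; KN(SiMe3)2 (1.05 equiv), −78 °C to rt; then K2CO3, MeOH, rt
Reagents that add atoms: none
Why: Proposed new method: O-silylation of 6 gives the 4-silyloxypyrylium triflate 10, whose unsubstituted alpha carbon takes up the nonstabilised ylide 11 (new C1–C2 bond) to give the 2H-pyran phosphonium salt 12; the second equivalent of KN(SiMe3)2 removes the proton next to phosphorus and the pyran opens (six-electron electrocyclic opening or its E1cB equivalent) to the ylide dienal 13, a push-pull system whose CH=C(OBn) bond can rotate to bring the ylide carbon next to the aldehyde. Ring closure is a 6-exo-trig intramolecular Wittig reaction of the ylide carbon C1 on the aldehyde carbon C6, and loss of Ph3PO, which carries away the former ring oxygen, leaves the benzene ring as its silyl ether 14. The closest known reactions are the conversion of 2,4,6-trisubstituted pyrylium salts into benzenes by alkylidenephosphoranes and the alpha-addition of Grignard reagents and silyl enol ethers to 4-silyloxypyrylium triflates made from 4-pyranones; new here is their combination on a 2,6-unsubstituted, 3,5-dioxygenated ring, where the carbonyl set free on ring opening is an aldehyde. No stereocentre remains, since the two sp3 centres of 12 are erased on aromatisation. The step needs attack at an alpha carbon and not at C4 or at silicon: the bulky OSiMe2tBu group between two alkoxy groups shields C4 and resists silyl transfer to the ylide carbon (the reason for preferring it to SiMe3), and attack at C2 or at C6 leads to the same arene. K2CO3 in methanol then cleaves only the aryl silyl ether, the primary alkyl silyl ether being stable to it.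

**Step 7**
Reactants: 15 2-(benzyloxy)-4-[3-(tert-butyldimethylsilyloxy)propyl]-6-methoxyphenol; 16 benzyl bromide
Product: 17 tert-butyl{3-[3,4-bis(benzyloxy)-5-methoxyphenyl]propoxy}dimethylsilane
Conditions: K2CO3, DMF, 60 °C
Reagents that add atoms: none
Why: Williamson ether synthesis, in which the phenoxide formed with K2CO3 is benzylated by SN2 reaction and the primary silyl ether is stable to the mild base.

**Step 8**
Reactants: 17 tert-butyl{3-[3,4-bis(benzyloxy)-5-methoxyphenyl]propoxy}dimethylsilane
Product: 18 3-[3,4-bis(benzyloxy)-5-methoxyphenyl]propan-1-ol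
Conditions: TsOH·H2O (cat.), MeOH, rt
Reagents that add atoms: none
Why: Acid-catalysed methanolysis should remove the primary tert-butyldimethylsilyl ether while the benzyl and methyl aryl ethers are inert.

**Step 9**
Reactants: 18 3-[3,4-bis(benzyloxy)-5-methoxyphenyl]propan-1-ol; 19 stearoyl chloride (octadecanoyl chloride)
Product: 20 3-[3,4-bis(benzyloxy)-5-methoxyphenyl]propyl octadecanoate
Conditions: Et3N, DMAP (cat.), CH2Cl2, 0 °C to rt
Reagents that add atoms: none
Why: DMAP-catalysed acylation of the primary alcohol by the acid chloride (nucleophilic acyl substitution), with no competing nucleophile left in the molecule.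

**Step 10**
Reactants: 20 3-[3,4-bis(benzyloxy)-5-methoxyphenyl]propyl octadecanoate
Product: 21 3-(3,4-dihydroxy-5-methoxyphenyl)propyl octadecanoate (target)
Conditions: H2 (1 atm), 10% Pd/C, EtOAc, rt
Reagents that add atoms: none
Why: Hydrogenolysis of both benzyl aryl ethers over Pd/C under neutral conditions should free the catechol without touching the ester or the arene.

**Compound list**
1 | benzyl glycidyl ether, racemic 2-[(benzyloxy)methyl]oxirane | C(OCc1ccccc1)C1CO1 | starting material
2 | 1-(benzyloxy)-3-methoxypropan-2-ol, racemic | COCC(O)COCc1ccccc1 | intermediate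
3 | 1-(benzyloxy)-3-methoxypropan-2-one | COCC(=O)COCc1ccccc1 | intermediate
4 | N,N-dimethylformamide dimethyl acetal | COC(OC)N(C)C | starting material
5 | (1Z,4Z)-2-(benzyloxy)-1,5-bis(dimethylamino)-4-methoxypenta-1,4-dien-3-one, each amino group trans to the carbonyl | CN(C)/C=C(OCc1ccccc1)/C(=O)/C(OC)=C/N(C)C | intermediate
6 | 3-(benzyloxy)-5-methoxy-4H-pyran-4-one | COC1=COC=C(OCc2ccccc2)C1=O | intermediate
7 | (4-bromobutoxy)(tert-butyl)dimethylsilane | CC(C)(C)[Si](C)(C)OCCCCBr | starting material
8 | triphenylphosphine | c1ccc(cc1)P(c1ccccc1)c1ccccc1 | starting material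
9 | [4-(tert-butyldimethylsilyloxy)butyl]triphenylphosphonium bromide | CC(C)(C)[Si](C)(C)OCCCC[P+](c1ccccc1)(c1ccccc1)c1ccccc1.[Br-] | intermediate
10 | 3-(benzyloxy)-4-(tert-butyldimethylsilyloxy)-5-methoxypyrylium trifluoromethanesulfonate | COc1c[o+]cc(OCc2ccccc2)c1O[Si](C)(C)C(C)(C)C.[O-]S(=O)(=O)C(F)(F)F | intermediate
11 | [4-(tert-butyldimethylsilyloxy)butylidene]triphenylphosphorane | CC(C)(C)[Si](C)(C)OCCCC=P(c1ccccc1)(c1ccccc1)c1ccccc1 | intermediate
12 | {1-[3-(benzyloxy)-4-(tert-butyldimethylsilyloxy)-5-methoxy-2H-pyran-2-yl]-4-(tert-butyldimethylsilyloxy)butyl}triphenylphosphonium trifluoromethanesulfonate, mixture of diastereomers | COC1=COC(C(CCCO[Si](C)(C)C(C)(C)C)[P+](c2ccccc2)(c2ccccc2)c2ccccc2)C(OCc2ccccc2)=C1O[Si](C)(C)C(C)(C)C.[O-]S(=O)(=O)C(F)(F)F | intermediate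
13 | (2Z,4E)-4-(benzyloxy)-3,9-bis(tert-butyldimethylsilyloxy)-2-methoxy-6-(triphenylphosphoranylidene)nona-2,4-dienal, drawn in the geometry that closes | O=C/C(OC)=C(O[Si](C)(C)C(C)(C)C)\C(OCc1ccccc1)=C/C(CCCO[Si](C)(C)C(C)(C)C)=P(c1ccccc1)(c1ccccc1)c1ccccc1 | intermediate
14 | tert-butyl{2-(benzyloxy)-4-[3-(tert-butyldimethylsilyloxy)propyl]-6-methoxyphenoxy}dimethylsilane | COc1cc(CCCO[Si](C)(C)C(C)(C)C)cc(OCc2ccccc2)c1O[Si](C)(C)C(C)(C)C | intermediate
15 | 2-(benzyloxy)-4-[3-(tert-butyldimethylsilyloxy)propyl]-6-methoxyphenol | COc1cc(CCCO[Si](C)(C)C(C)(C)C)cc(OCc2ccccc2)c1O | intermediate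
16 | benzyl bromide | BrCc1ccccc1 | starting material
17 | tert-butyl{3-[3,4-bis(benzyloxy)-5-methoxyphenyl]propoxy}dimethylsilane | COc1cc(CCCO[Si](C)(C)C(C)(C)C)cc(OCc2ccccc2)c1OCc1ccccc1 | intermediate
18 | 3-[3,4-bis(benzyloxy)-5-methoxyphenyl]propan-1-ol | COc1cc(CCCO)cc(OCc2ccccc2)c1OCc1ccccc1 | intermediate
19 | stearoyl chloride (octadecanoyl chloride) | CCCCCCCCCCCCCCCCCC(=O)Cl | starting material
20 | 3-[3,4-bis(benzyloxy)-5-methoxyphenyl]propyl octadecanoate | CCCCCCCCCCCCCCCCCC(=O)OCCCc1cc(OC)c(OCc2ccccc2)c(OCc2ccccc2)c1 | intermediate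
21 | 3-(3,4-dihydroxy-5-methoxyphenyl)propyl octadecanoate | CCCCCCCCCCCCCCCCCC(=O)OCCCc1cc(O)c(O)c(OC)c1 | target

**Step count**
Total: 10 steps. Longest linear sequence: 9 steps (steps 1 to 4, then 6 to 10); step 5 is the side branch.

**Steps most likely to fail**

Step 6. Several processes could defeat it: transfer of the silyl group from the pyrylium ion to the ylide carbon, addition at C4, or decay of the ring-opened dienal before the Wittig closure. The fallback builds the arene from a benzenoid by known reactions. It sets out from benzyl bromide 16, which with commercial 3,4-dihydroxy-5-methoxybenzaldehyde and K2CO3 in DMF should give 3,4-bis(benzyloxy)-5-methoxybenzaldehyde F1. A Horner–Wadsworth–Emmons reaction with triethyl phosphonoacetate and NaH in THF should give ethyl (E)-3-[3,4-bis(benzyloxy)-5-methoxyphenyl]prop-2-enoate F2. Conjugate reduction with NaBH4 and NiCl2·6H2O in MeOH at 0 °C, which spares benzyl ethers, should give ethyl 3-[3,4-bis(benzyloxy)-5-methoxyphenyl]propanoate F3. LiAlH4 in THF then reduces the ester, and the fallback comes back to the route at alcohol 18.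

Step 3. The second aminomethylenation may stall at the mono-enaminone, or the material may decompose at the temperature needed. The fallback sets out from ketone 3 and uses a double Claisen formylation: NaH (2.5 equiv) and excess ethyl formate in THF should give the disodium salt of 2-(benzyloxy)-1,5-dihydroxy-4-methoxypenta-1,4-dien-3-one F4. Acidification with HCl cyclises it with loss of water, and the fallback comes back to the route at pyranone 6.

Step 5. Quaternisation may be slow, and adventitious HBr may strip the silyl ether on prolonged heating. The fallback reverses the order of the two operations. It sets out from triphenylphosphine 8, which with 4-bromobutan-1-ol in MeCN at reflux should give (4-hydroxybutyl)triphenylphosphonium bromide F5. Silylation with tBuMe2SiCl and imidazole in CH2Cl2 then comes back to the route at salt 9.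

**Further compounds**
F1 | step 6 | 3,4-bis(benzyloxy)-5-methoxybenzaldehyde | COc1cc(C=O)cc(OCc2ccccc2)c1OCc1ccccc1
F2 | step 6 | ethyl (E)-3-[3,4-bis(benzyloxy)-5-methoxyphenyl]prop-2-enoate | CCOC(=O)/C=C/c1cc(OC)c(OCc2ccccc2)c(OCc2ccccc2)c1
F3 | step 6 | ethyl 3-[3,4-bis(benzyloxy)-5-methoxyphenyl]propanoate | CCOC(=O)CCc1cc(OC)c(OCc2ccccc2)c(OCc2ccccc2)c1
F4 | step 3 | disodium salt of 2-(benzyloxy)-1,5-dihydroxy-4-methoxypenta-1,4-dien-3-one, enolate geometry not fixed | [Na+].[Na+].[O-]C=C(OCc1ccccc1)C(=O)C(OC)=C[O-]
F5 | step 5 | (4-hydroxybutyl)triphenylphosphonium bromide | OCCCC[P+](c1ccccc1)(c1ccccc1)c1ccccc1.[Br-]
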